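**Plan**

- Retrosynthesis: with both phenols masked as benzyl ethers, the C7 carbinol goes back to an aryl ketone. The oxolane is cut at C4–C5 (C5 is the acetal CH2 of a methoxymethyl ether on O1), then C7–aryl is cut to an aryllithium and a γ-lactone carbonyl. O1–C2 is cut by taking out the inserted oxygen, leaving a 3-(arylmethyl)cyclobutanone built from an allylarene and dichloroketene.
- Enabling feature: oxolane C3, which carries the CH2Ar arm, has two ring neighbours, C2 and C4. Together with C7 they trace a four-carbon loop C2–C3–C4–C7 in which C2 and C4 are the mirror-related α-CH2 groups of a prochiral cyclobutanone and C7 is its carbonyl carbon.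
- Forward order of rings: cyclobutanone ([2+2], dechlorination), then γ-lactone by oxygen insertion (step 4), then lactone opened by the aryllithium (C7 becomes a ketone), then oxolane closed at C4–C5, ketone reduction, debenzylation.
- Stereochemistry: C3 (R) comes from the catalyst's choice between the two enantiotopic CH2 groups in step 4. C4 (R) is set trans to C3 by the closure and by equilibration α to the ketone. C7 (S) comes from ligand-controlled transfer hydrogenation.
- Locants in the discussion are those of the target oxolane (O1, C2, C3 with the CH2Ar arm, C4 with the C7 arm, C5; C7 is the carbinol carbon). Systematic names in the list may count the ring the other way round.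

Key step: step 4

Assumption: which antipode of the phosphoric acid gives the R lactone cannot be fixed on paper, so the route is written with the (S)-acid; the configuration of 8 is to be checked at that stage and the mirror-image acid used, with nothing else changed, if the sense proves opposite.

**Route**

Step 1
Reactants: 1 4-allyl-2,6-dimethoxyphenol
Product: 2 5-allyl-2-(benzyloxy)-1,3-dimethoxybenzene
Conditions: BnBr, K2CO3, DMF, 60 °C
Reagents that add atoms: benzyl bromide, BrCc1ccccc1
Why: Williamson O-alkylation of the acidic syringyl phenoxide with a reactive benzylic bromide should proceed cleanly, the allyl group and the methyl ethers being inert to carbonate base.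

Step 2
Reactants: 2 5-allyl-2-(benzyloxy)-1,3-dimethoxybenzene; 3 trichloroacetyl chloride
Product: 5 2,2-dichloro-3-{[4-(benzyloxy)-3,5-dimethoxyphenyl]methyl}cyclobutan-1-one (racemic), via dichloroketene 4 (not isolated)
Conditions: Zn–Cu couple, POCl3, Et2O, reflux, slow addition of 3
Reagents that add atoms: none
Why: Zinc dehalogenates 3 to dichloroketene, which undergoes the thermal ketene–alkene [2+2] cycloaddition with the terminal olefin so that the ketene carbonyl carbon bonds to the CH2 terminus, giving the 2,2-dichloro-3-substituted cyclobutanone regioselectively, while POCl3 ties up ZnCl2 and so spares the electron-rich arene; the one stereocentre is racemic and loses its meaning in step 3.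

Step 3
Reactants: 5 2,2-dichloro-3-{[4-(benzyloxy)-3,5-dimethoxyphenyl]methyl}cyclobutan-1-one
Product: 6 3-{[4-(benzyloxy)-3,5-dimethoxyphenyl]methyl}cyclobutan-1-one
Conditions: Zn dust, AcOH, rt → 60 °C
Reagents that add atoms: none
Why: Reductive dechlorination of an α,α-dichloroketone by zinc in acetic acid (zinc enolate formation and protonation, twice) leaves the benzyl ether and the four-membered ring intact and gives the achiral, mirror-symmetric ketone.

Step 4
Reactants: 6 3-{[4-(benzyloxy)-3,5-dimethoxyphenyl]methyl}cyclobutan-1-one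
Product: 8 (4R)-4-{[4-(benzyloxy)-3,5-dimethoxyphenyl]methyl}oxolan-2-one, via Criegee hydroperoxy hemiketal 7 (not isolated)
Conditions: (S)-3,3'-di(pyren-1-yl)-5,5',6,6',7,7',8,8'-octahydro-1,1'-binaphthalene-2,2'-diyl hydrogen phosphate (10 mol %), 30 % aq H2O2 (1.5 equiv), CHCl3, −40 °C
Reagents that add atoms: hydrogen peroxide, OO
Why: The phosphoric acid activates the strained carbonyl and the peroxide through a hydrogen-bond relay, H2O2 adds to give the Criegee hemiketal 7, and one α-CH2 shifts from carbon to oxygen with loss of water, relief of four-ring strain making the shift fast even at low temperature. The closest known reaction type is the chiral-Brønsted-acid-catalysed Baeyer–Villiger desymmetrisation of 3-substituted cyclobutanones with aqueous hydrogen peroxide. The γ-lactone ring arises by ring expansion, a 1,2-shift within the existing carbocycle and not a cyclisation of an open chain, and this shift creates the O1–C2 bond of the later oxolane. The ring carbon bearing the CH2Ar arm becomes the R stereocentre because the chiral phosphate pocket should hold the Criegee adduct so that only one of the two enantiotopic CH2 groups lies antiperiplanar to the breaking O–O bond. Only enantiotopic-group selection is required: the two α-carbons are constitutionally identical, so no regiochemical question arises, and the strained ketone should be far more reactive toward peroxide than the alkoxyarene or the benzyl ether.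

Step 5
Reactants: 9 4-bromo-2,6-dimethoxyphenol
Product: 10 2-(benzyloxy)-5-bromo-1,3-dimethoxybenzene
Conditions: BnBr, K2CO3, DMF, 60 °C
Reagents that add atoms: benzyl bromide, BrCc1ccccc1
Why: The same Williamson O-alkylation as in step 1 should apply, the aryl bromide being untouched by carbonate base.

Step 6
Reactants: 8 (4R)-4-{[4-(benzyloxy)-3,5-dimethoxyphenyl]methyl}oxolan-2-one; 10 2-(benzyloxy)-5-bromo-1,3-dimethoxybenzene
Product: 13 (3R)-1-[4-(benzyloxy)-3,5-dimethoxyphenyl]-3-{[4-(benzyloxy)-3,5-dimethoxyphenyl]methyl}-4-hydroxybutan-1-one, via aryllithium 11 (not isolated), via lithium hemiketal alkoxide 12 (not isolated)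
Conditions: 10, n-BuLi, THF, −78 °C; then 8, −78 °C; sat. aq NH4Cl at −78 °C
Reagents that add atoms: none
Why: Bromine–lithium exchange gives aryllithium 11, whose addition to the lactone carbonyl should stop at the tetrahedral lithium alkoxide 12 at −78 °C, so that cold protonation releases the γ-hydroxy aryl ketone without a second addition; the stereocentre sits β to the new ketone and cannot enolise.

Step 7
Reactants: 13 (3R)-1-[4-(benzyloxy)-3,5-dimethoxyphenyl]-3-{[4-(benzyloxy)-3,5-dimethoxyphenyl]methyl}-4-hydroxybutan-1-one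
Product: 14 (3R)-1-[4-(benzyloxy)-3,5-dimethoxyphenyl]-3-{[4-(benzyloxy)-3,5-dimethoxyphenyl]methyl}-4-(methoxymethoxy)butan-1-one
Conditions: MeOCH2Cl, iPr2NEt, CH2Cl2, 0 °C → rt
Reagents that add atoms: chloromethyl methyl ether, COCCl
Why: Alkylation of the primary alcohol by the α-chloro ether under amine base traps the open-chain hydroxy ketone as its methoxymethyl acetal, which blocks hemiketal formation and at the same time installs the CH2 that becomes C5.

Step 8
Reactants: 14 (3R)-1-[4-(benzyloxy)-3,5-dimethoxyphenyl]-3-{[4-(benzyloxy)-3,5-dimethoxyphenyl]methyl}-4-(methoxymethoxy)butan-1-one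
Product: 17 [(3R,4R)-4-{[4-(benzyloxy)-3,5-dimethoxyphenyl]methyl}oxolan-3-yl][4-(benzyloxy)-3,5-dimethoxyphenyl]methanone, via trimethylsilyl enol ether 15 (not isolated), via oxocarbenium triflate 16 (not isolated)
Conditions: Me3SiOTf (1.2 equiv), iPr2NEt (1.3 equiv), CH2Cl2, 0 °C; then Me3SiOTf (1.0 equiv), −40 → 0 °C; aq NaHCO3; then 1,8-diazabicyclo[5.4.0]undec-7-ene (0.2 equiv), CH2Cl2, rt
Reagents that add atoms: none
Why: Proposed new method: soft enolisation with Me3SiOTf and iPr2NEt should give the (Z)-silyl enol ether 15 (only the CH2 flank of the aryl ketone can enolise), further Me3SiOTf should ionise the O–CH2–OMe acetal at its less hindered methoxy oxygen to the O-methylene oxocarbenium ion 16 with loss of Me3SiOMe, and the tethered enol carbon should add to it in a 5-(enolexo)-endo-trig Mukaiyama-type closure that forms C4–C5 and returns the ketone; the new C4 centre is α to the carbonyl, so the kinetic preference for the trans envelope is backed by amidine-base equilibration to the more stable trans isomer while C3 is untouched; the closest known reaction types are the one-pot silyl triflate/amine enol silane formation–Mukaiyama addition to acetals, the capture of methoxymethyl-ether-derived oxocarbenium ions by carbon nucleophiles, and the enol-to-oxocarbenium aldol closure that delivers 3-acyloxolanes in Prins–pinacol-type annulations.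

Step 9
Reactants: 17 [(3R,4R)-4-{[4-(benzyloxy)-3,5-dimethoxyphenyl]methyl}oxolan-3-yl][4-(benzyloxy)-3,5-dimethoxyphenyl]methanone
Product: 18 (S)-[4-(benzyloxy)-3,5-dimethoxyphenyl][(3R,4R)-4-{[4-(benzyloxy)-3,5-dimethoxyphenyl]methyl}oxolan-3-yl]methanol
Conditions: RuCl[(S,S)-TsDPEN](p-cymene) (2 mol %; TsDPEN = N-tosyl-1,2-diphenylethylenediamine), HCO2H–Et3N (5:2), EtOAc, 40 °C
Reagents that add atoms: none
Why: Noyori–Ikariya asymmetric transfer hydrogenation of an aryl ketone delivers hydride through the six-membered metal–ligand bifunctional transition state, and the (S,S)-ligand should give the S carbinol in the same sense as for simple aryl alkyl ketones (priorities OH > aryl > ring carbon); a Felkin–Anh analysis with the C3 branch as the large group points to the same face, and the α-centre stays trans because that is its thermodynamic arrangement.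

Step 10
Reactants: 18 (S)-[4-(benzyloxy)-3,5-dimethoxyphenyl][(3R,4R)-4-{[4-(benzyloxy)-3,5-dimethoxyphenyl]methyl}oxolan-3-yl]methanol
Product: 19 4-{[(3R,4R)-4-[(S)-hydroxy(4-hydroxy-3,5-dimethoxyphenyl)methyl]oxolan-3-yl]methyl}-2,6-dimethoxyphenol (CNP0257794.1)
Conditions: H2 (1 atm), Pd/C (10 %), EtOAc–EtOH, rt, stopped after uptake of two equivalents
Reagents that add atoms: none
Why: Catalytic hydrogenolysis of the two aryl benzyl ethers should be much faster than C–O cleavage of the secondary benzylic alcohol in a neutral, acid-free medium, and no stereocentre is touched.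

**Compound list**

1 | 4-allyl-2,6-dimethoxyphenol | C=CCc1cc(OC)c(O)c(OC)c1 | starting material
2 | 5-allyl-2-(benzyloxy)-1,3-dimethoxybenzene | C=CCc1cc(OC)c(OCc2ccccc2)c(OC)c1 | intermediate
3 | trichloroacetyl chloride | ClC(=O)C(Cl)(Cl)Cl | starting material
4 | dichloroketene | ClC(Cl)=C=O | intermediate
5 | 2,2-dichloro-3-{[4-(benzyloxy)-3,5-dimethoxyphenyl]methyl}cyclobutan-1-one (racemic) | COc1cc(CC2CC(=O)C2(Cl)Cl)cc(OC)c1OCc1ccccc1 | intermediate
6 | 3-{[4-(benzyloxy)-3,5-dimethoxyphenyl]methyl}cyclobutan-1-one | COc1cc(CC2CC(=O)C2)cc(OC)c1OCc1ccccc1 | intermediate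
7 | 3-{[4-(benzyloxy)-3,5-dimethoxyphenyl]methyl}-1-hydroperoxycyclobutan-1-ol (Criegee adduct) | COc1cc(CC2CC(O)(OO)C2)cc(OC)c1OCc1ccccc1 | intermediate
8 | (4R)-4-{[4-(benzyloxy)-3,5-dimethoxyphenyl]methyl}oxolan-2-one | COc1cc(C[C@@H]2CC(=O)OC2)cc(OC)c1OCc1ccccc1 | intermediate
9 | 4-bromo-2,6-dimethoxyphenol | COc1cc(Br)cc(OC)c1O | starting material
10 | 2-(benzyloxy)-5-bromo-1,3-dimethoxybenzene | COc1cc(Br)cc(OC)c1OCc1ccccc1 | intermediate
11 | [4-(benzyloxy)-3,5-dimethoxyphenyl]lithium | COc1cc([Li])cc(OC)c1OCc1ccccc1 | intermediate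
12 | lithium (4R)-2-[4-(benzyloxy)-3,5-dimethoxyphenyl]-4-{[4-(benzyloxy)-3,5-dimethoxyphenyl]methyl}oxolan-2-olate (C2 unassigned) | COc1cc(C[C@@H]2CC([O-])(c3cc(OC)c(OCc4ccccc4)c(OC)c3)OC2)cc(OC)c1OCc1ccccc1.[Li+] | intermediate
13 | (3R)-1-[4-(benzyloxy)-3,5-dimethoxyphenyl]-3-{[4-(benzyloxy)-3,5-dimethoxyphenyl]methyl}-4-hydroxybutan-1-one | COc1cc(C[C@@H](CO)CC(=O)c2cc(OC)c(OCc3ccccc3)c(OC)c2)cc(OC)c1OCc1ccccc1 | intermediate
14 | (3R)-1-[4-(benzyloxy)-3,5-dimethoxyphenyl]-3-{[4-(benzyloxy)-3,5-dimethoxyphenyl]methyl}-4-(methoxymethoxy)butan-1-one | COc1cc(C[C@@H](COCOC)CC(=O)c2cc(OC)c(OCc3ccccc3)c(OC)c2)cc(OC)c1OCc1ccccc1 | intermediate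
15 | {[(1Z,3R)-1-[4-(benzyloxy)-3,5-dimethoxyphenyl]-3-{[4-(benzyloxy)-3,5-dimethoxyphenyl]methyl}-4-(methoxymethoxy)but-1-en-1-yl]oxy}trimethylsilane | COc1cc(C[C@@H](COCOC)/C=C(\O[Si](C)(C)C)c2cc(OC)c(OCc3ccccc3)c(OC)c2)cc(OC)c1OCc1ccccc1 | intermediate
16 | [(2R,3Z)-4-[4-(benzyloxy)-3,5-dimethoxyphenyl]-2-{[4-(benzyloxy)-3,5-dimethoxyphenyl]methyl}-4-[(trimethylsilyl)oxy]but-3-en-1-yl](methylidene)oxonium trifluoromethanesulfonate | COc1cc(C[C@@H](C[O+]=C)/C=C(\O[Si](C)(C)C)c2cc(OC)c(OCc3ccccc3)c(OC)c2)cc(OC)c1OCc1ccccc1.[O-]S(=O)(=O)C(F)(F)F | intermediate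
17 | [(3R,4R)-4-{[4-(benzyloxy)-3,5-dimethoxyphenyl]methyl}oxolan-3-yl][4-(benzyloxy)-3,5-dimethoxyphenyl]methanone (trans) | COc1cc(C[C@H]2COC[C@@H]2C(=O)c2cc(OC)c(OCc3ccccc3)c(OC)c2)cc(OC)c1OCc1ccccc1 | intermediate
18 | (S)-[4-(benzyloxy)-3,5-dimethoxyphenyl][(3R,4R)-4-{[4-(benzyloxy)-3,5-dimethoxyphenyl]methyl}oxolan-3-yl]methanol | COc1cc(C[C@H]2COC[C@@H]2[C@H](O)c2cc(OC)c(OCc3ccccc3)c(OC)c2)cc(OC)c1OCc1ccccc1 | intermediate
19 | 4-{[(3R,4R)-4-[(S)-hydroxy(4-hydroxy-3,5-dimethoxyphenyl)methyl]oxolan-3-yl]methyl}-2,6-dimethoxyphenol | COc1cc(C[C@H]2COC[C@@H]2[C@H](O)c2cc(OC)c(O)c(OC)c2)cc(OC)c1O | target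

**Step count and risks**

Total steps: 10. Longest linear sequence: 9 steps (1 → 2 → 5 → 6 → 8 → 13 → 14 → 17 → 18 → 19); step 5 is a one-step side branch to 10.

Steps most likely to fail:

1. Step 8 (proposed new method). The acetal may ionise toward the methoxymethyl cation instead of the O-methylene oxocarbenium ion, so that the protecting group is merely lost or transferred. The 5-endo closure may also be slower than desilylation of the enol ether, or slower than Friedel–Crafts attack of the electron-rich benzyl ring on the cation. The fallback uses known chemistry, sets out from lactone 8 and returns at 17, replacing steps 6 to 8. The lithium enolate of 8 (LiN(iPr)2, THF, −78 °C) is hydroxymethylated with monomeric formaldehyde anti to the ring substituent to give the trans lactone (3S,4R)-4-{[4-(benzyloxy)-3,5-dimethoxyphenyl]methyl}-3-(hydroxymethyl)oxolan-2-one F1. Silylation (tBuMe2SiCl, imidazole, DMF) gives the silyl ether (3S,4R)-4-{[4-(benzyloxy)-3,5-dimethoxyphenyl]methyl}-3-{[(tert-butyldimethylsilyl)oxy]methyl}oxolan-2-one F2. Aryllithium 11 at −78 °C opens F2 to the hydroxy ketone (2S,3R)-1-[4-(benzyloxy)-3,5-dimethoxyphenyl]-3-{[4-(benzyloxy)-3,5-dimethoxyphenyl]methyl}-2-{[(tert-butyldimethylsilyl)oxy]methyl}-4-hydroxybutan-1-one F3. Mesylation (MeSO2Cl, Et3N, CH2Cl2, 0 °C) gives (2R,3S)-4-[4-(benzyloxy)-3,5-dimethoxyphenyl]-2-{[4-(benzyloxy)-3,5-dimethoxyphenyl]methyl}-3-{[(tert-butyldimethylsilyl)oxy]methyl}-4-oxobutyl methanesulfonate F4. Bu4NF in THF then removes the silyl group, and the freed alkoxide closes the oxolane by 5-exo-tet Williamson displacement of the mesylate. This gives the cis ketone [(3S,4R)-4-{[4-(benzyloxy)-3,5-dimethoxyphenyl]methyl}oxolan-3-yl][4-(benzyloxy)-3,5-dimethoxyphenyl]methanone F5, cis because the ring now runs through the former hydroxymethyl carbon. 1,8-Diazabicyclo[5.4.0]undec-7-ene in CH2Cl2 epimerises the ketone α-carbon to the trans isomer 17. In this variant C4–C5 comes from a lactone-enolate aldol and the ring closes through a C–O bond, and the ring oxygen then stems from formaldehyde.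

2. Step 4. Discrimination between the two enantiotopic methylene groups in the Criegee adduct may be incomplete, because the aryl group that the catalyst pocket recognises is one CH2 further from the ring than in 3-aryl substrates; the lactone would then be formed with insufficient enantiomeric purity. The fallback sets out from 6 and returns at 8. Enantioselective deprotonation of 6 with a homochiral lithium amide (LiN[(S)-CH(Me)Ph]2 or its antipode, whichever gives the R series, Me3SiCl in-situ quench, THF, −100 °C) gives the silyl enol ether {[(3R)-3-{[4-(benzyloxy)-3,5-dimethoxyphenyl]methyl}cyclobut-1-en-1-yl]oxy}trimethylsilane F6. Ozonolysis of the enol double bond (O3, CH2Cl2–MeOH, −78 °C) with NaBH4 work-up gives (3R)-4-[4-(benzyloxy)-3,5-dimethoxyphenyl]-3-(hydroxymethyl)butanoic acid F7, which lactonises on acidification to 8. The stereocentre is then set by selective proton abstraction and the lactone oxygen arrives by oxidative cleavage.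

3. Step 6. The tetrahedral adduct may collapse early and take up a second aryllithium to give a tertiary alcohol, or the aryllithium may enolise the lactone; the free γ-hydroxy ketone may also dehydrate through its hemiketal on handling. The fallback sets out from 8 and returns at 14, bypassing 13. Aminolysis of 8 (Me(MeO)NH·HCl, AlMe3, CH2Cl2, 0 °C → rt) gives (3R)-4-[4-(benzyloxy)-3,5-dimethoxyphenyl]-3-(hydroxymethyl)-N-methoxy-N-methylbutanamide F8. Immediate protection (MeOCH2Cl, iPr2NEt, CH2Cl2) gives (3R)-4-[4-(benzyloxy)-3,5-dimethoxyphenyl]-N-methoxy-3-[(methoxymethoxy)methyl]-N-methylbutanamide F9. Aryllithium 11 (THF, −78 °C) adds once to F9 through the stable N-methoxy chelate and gives 14 on work-up.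

**Further compounds**

F1 | step 8 | (3S,4R)-4-{[4-(benzyloxy)-3,5-dimethoxyphenyl]methyl}-3-(hydroxymethyl)oxolan-2-one | COc1cc(C[C@H]2COC(=O)[C@@H]2CO)cc(OC)c1OCc1ccccc1
F2 | step 8 | (3S,4R)-4-{[4-(benzyloxy)-3,5-dimethoxyphenyl]methyl}-3-{[(tert-butyldimethylsilyl)oxy]methyl}oxolan-2-one | COc1cc(C[C@H]2COC(=O)[C@@H]2CO[Si](C)(C)C(C)(C)C)cc(OC)c1OCc1ccccc1
F3 | step 8 | (2S,3R)-1-[4-(benzyloxy)-3,5-dimethoxyphenyl]-3-{[4-(benzyloxy)-3,5-dimethoxyphenyl]methyl}-2-{[(tert-butyldimethylsilyl)oxy]methyl}-4-hydroxybutan-1-one | COc1cc(C[C@@H](CO)[C@@H](CO[Si](C)(C)C(C)(C)C)C(=O)c2cc(OC)c(OCc3ccccc3)c(OC)c2)cc(OC)c1OCc1ccccc1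
F4 | step 8 | (2R,3S)-4-[4-(benzyloxy)-3,5-dimethoxyphenyl]-2-{[4-(benzyloxy)-3,5-dimethoxyphenyl]methyl}-3-{[(tert-butyldimethylsilyl)oxy]methyl}-4-oxobutyl methanesulfonate | COc1cc(C[C@@H](COS(C)(=O)=O)[C@@H](CO[Si](C)(C)C(C)(C)C)C(=O)c2cc(OC)c(OCc3ccccc3)c(OC)c2)cc(OC)c1OCc1ccccc1
F5 | step 8 | [(3S,4R)-4-{[4-(benzyloxy)-3,5-dimethoxyphenyl]methyl}oxolan-3-yl][4-(benzyloxy)-3,5-dimethoxyphenyl]methanone (cis) | COc1cc(C[C@H]2COC[C@H]2C(=O)c2cc(OC)c(OCc3ccccc3)c(OC)c2)cc(OC)c1OCc1ccccc1
F6 | step 4 | {[(3R)-3-{[4-(benzyloxy)-3,5-dimethoxyphenyl]methyl}cyclobut-1-en-1-yl]oxy}trimethylsilane | COc1cc(C[C@@H]2CC(O[Si](C)(C)C)=C2)cc(OC)c1OCc1ccccc1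
F7 | step 4 | (3R)-4-[4-(benzyloxy)-3,5-dimethoxyphenyl]-3-(hydroxymethyl)butanoic acid | COc1cc(C[C@@H](CO)CC(=O)O)cc(OC)c1OCc1ccccc1
F8 | step 6 | (3R)-4-[4-(benzyloxy)-3,5-dimethoxyphenyl]-3-(hydroxymethyl)-N-methoxy-N-methylbutanamide | COc1cc(C[C@@H](CO)CC(=O)N(C)OC)cc(OC)c1OCc1ccccc1
F9 | step 6 | (3R)-4-[4-(benzyloxy)-3,5-dimethoxyphenyl]-N-methoxy-3-[(methoxymethoxy)methyl]-N-methylbutanamide | COc1cc(C[C@@H](COCOC)CC(=O)N(C)OC)cc(OC)c1OCc1ccccc1
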